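Cuts: the C3–C4 oxirane goes back to a Z alkene and the C9 and C14 ketones to carbinols. The 14-membered carbocycle is then opened at C1–C14 and the chain divided at C8–C9, C5–C6 and C2–C3.
Enabling feature: the run C14(=O)–C1(isopropyl)=C2–C3/C4(oxirane) inside the 14-membered ring is a hidden (1E,3Z)-dienyl carbinol. This is what forms when H and an aldehyde carbon add cis to the alkyne of a 1,3-enyne, with C–C bonding at the alkyne carbon far from the alkene.
Forward order: Sonogashira coupling (C2–C3), copper-catalysed allylic coupling (C5–C6), Evans aldol (C8–C9), nickel-catalysed reductive closure of the carbocycle (C1–C14), oxirane last.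
sp3 centres: C12 from (R)-citronellal, C13 from D-proline aminoxylation, C8 from the (R)-benzyloxazolidinone syn aldol. The C9 and C14 carbinol centres are erased by oxidation.
Alkenes and oxirane: Z-C3=C4 from anti-carbomagnesiation of propargyl alcohol, and E-C1=C2 from the cis addition in the ring closure. The (3S,4R)-oxirane comes from the Z alkene and the L-series Shi ketone (1,2:4,5-di-O-isopropylidene-β-L-erythro-2,3-hexodiulo-2,6-pyranose).

Key step: step 18

Numbering: C1 bears isopropyl, C2 is the vinylic CH, C3/C4 carry the oxirane (methyl on C4), and C8 bears the hydroxymethyl carbon C18. C9 and C14 are the ketones, C12 bears methyl and C13 bears hydroxyl.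
Assumption: the two C14 epimers of the macrocyclic carbinol are carried on together because both give the same ketone. The facial sense of the Shi epoxidation is taken from the spiro transition-state model and is assumed not to be overridden by the ring conformation.

Step 1
Reactants: 1 propargyl alcohol
Product: 3 (Z)-3-iodo-2-methylprop-2-en-1-ol, via alkenyl dimagnesium species 2 (not isolated)
Conditions: MeMgBr (2.5 equiv), CuI (10 mol%), THF, -10 °C to rt; then I2, THF, 0 °C
Reagents that add atoms: methylmagnesium bromide C[Mg]Br; iodine II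
Why: Copper-catalysed anti-carbomagnesiation of the propargylic alkoxide puts methyl on the inner alkyne carbon (C4) and magnesium on the terminal carbon (C3) cis to the CH2O group through a five-membered chelate, and iodinolysis with retention should then give only the Z iodide.

Step 2
Reactants: 3 (Z)-3-iodo-2-methylprop-2-en-1-ol; 4 3-methylbut-1-yne
Product: 5 (Z)-2,6-dimethylhept-2-en-4-yn-1-ol
Conditions: PdCl2(PPh3)2 (2 mol%), CuI (4 mol%), Et3N, THF, 0 °C to rt
Reagents that add atoms: none
Why: Sonogashira coupling of an alkenyl iodide with a terminal alkyne forms C2–C3 with retention of the Z geometry and tolerates the free hydroxyl group.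

Step 3
Reactants: 5 (Z)-2,6-dimethylhept-2-en-4-yn-1-ol
Product: 6 (Z)-1-bromo-2,6-dimethylhept-2-en-4-yne
Conditions: CBr4, PPh3, CH2Cl2, -20 to 0 °C
Reagents that add atoms: carbon tetrabromide BrC(Br)(Br)Br
Why: Appel bromination displaces the oxyphosphonium group at the primary allylic carbon in an SN2 sense under neutral, cold conditions, which should keep the Z alkene and the alkyne intact.

Step 4
Reactants: 6 (Z)-1-bromo-2,6-dimethylhept-2-en-4-yne; 7 (4-bromobutoxy)(tert-butyl)dimethylsilane
Product: 9 (Z)-tert-butyl[(6,10-dimethylundec-6-en-8-yn-1-yl)oxy]dimethylsilane, via Grignard reagent 8 (not isolated)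
Conditions: 7, Mg, THF, rt to 40 °C; then 6, Li2CuCl4 (5 mol%), THF, -78 to 0 °C
Reagents that add atoms: none
Why: Copper-catalysed Grignard cross-coupling with a primary allylic bromide (Kochi-type coupling) forms C5–C6; Li2CuCl4 in THF at low temperature favours a dialkylcuprate that substitutes directly at the bromine-bearing carbon with retention of the Z geometry instead of with allylic transposition.

Step 5
Reactants: 9 (Z)-tert-butyl[(6,10-dimethylundec-6-en-8-yn-1-yl)oxy]dimethylsilane
Product: 10 (Z)-6,10-dimethylundec-6-en-8-yn-1-ol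
Conditions: Bu4NF, THF, 0 °C to rt
Reagents that add atoms: none
Why: Fluoride-induced cleavage of a primary silyl ether is driven by the strong Si–F bond and does not touch the enyne.

Step 6
Reactants: 10 (Z)-6,10-dimethylundec-6-en-8-yn-1-ol
Product: 12 (Z)-6,10-dimethylundec-6-en-8-ynoic acid, via aldehyde 11 (not isolated)
Conditions: TEMPO (2,2,6,6-tetramethylpiperidin-1-oxyl, 20 mol%), PhI(OAc)2 (2.2 equiv), MeCN/H2O 1:1, rt
Reagents that add atoms: water O
Why: Oxoammonium-catalysed oxidation (TEMPO with PhI(OAc)2) in aqueous acetonitrile carries the primary alcohol through aldehyde 11 and its hydrate to the acid while alkenes and alkynes are left alone.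

Step 7
Reactants: 12 (Z)-6,10-dimethylundec-6-en-8-ynoic acid; 13 (R)-4-benzyloxazolidin-2-one
Product: 15 (R)-4-benzyl-3-[(Z)-6,10-dimethylundec-6-en-8-ynoyl]oxazolidin-2-one, via mixed pivalic anhydride 14 (not isolated)
Conditions: PivCl, Et3N, THF, -20 °C; then LiCl, 13, -20 °C to rt
Reagents that add atoms: none
Why: N-acylation of the Evans auxiliary through the mixed pivalic anhydride works because the tert-butyl group shields the pivaloyl carbonyl, so that the LiCl-activated oxazolidinone attacks the unbranched acyl group.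

Step 8
Reactants: 16 (R)-citronellal
Product: 18 (2S,3R)-3,7-dimethyl-2-[(phenylamino)oxy]oct-6-en-1-ol, via aminoxy aldehyde 17 (not isolated)
Conditions: PhNO, D-proline (20 mol%), MeCN, -20 °C; then NaBH4, MeOH, 0 °C
Reagents that add atoms: nitrosobenzene O=Nc1ccccc1
Why: Proline-catalysed alpha-aminoxylation: the enamine of 16 attacks the oxygen of nitrosobenzene, which is held by the carboxylic acid of the catalyst, so that D-proline sets 13S (C2 of 18) under catalyst control whatever the neighbouring methyl centre prefers, and immediate borohydride reduction forestalls epimerization.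

Step 9
Reactants: 18 (2S,3R)-3,7-dimethyl-2-[(phenylamino)oxy]oct-6-en-1-ol
Product: 19 (2S,3R)-3,7-dimethyloct-6-ene-1,2-diol
Conditions: Zn, AcOH/EtOH, rt
Reagents that add atoms: none
Why: Reductive N–O bond cleavage with zinc in acetic acid frees the secondary hydroxyl group without touching the trisubstituted alkene or either stereocentre.

Step 10
Reactants: 19 (2S,3R)-3,7-dimethyloct-6-ene-1,2-diol
Product: 21 (2S,3R)-1-[(4-methoxybenzyl)oxy]-3,7-dimethyloct-6-en-2-ol, via dibutylstannylene acetal 20 (not isolated)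
Conditions: Bu2SnO, toluene, reflux (Dean–Stark); then PMBCl, Bu4NI (cat.), toluene, 90 °C
Reagents that add atoms: 4-methoxybenzyl chloride COc1ccc(CCl)cc1
Why: Stannylene-acetal-mediated regioselective O-alkylation exploits the higher nucleophilicity of the primary oxygen in the dibutylstannylene, so that only the C14 oxygen is benzylated.

Step 11
Reactants: 21 (2S,3R)-1-[(4-methoxybenzyl)oxy]-3,7-dimethyloct-6-en-2-ol
Product: 22 tert-butyl{[(2S,3R)-1-[(4-methoxybenzyl)oxy]-3,7-dimethyloct-6-en-2-yl]oxy}dimethylsilane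
Conditions: TBSOTf, 2,6-lutidine, CH2Cl2, -78 to 0 °C
Reagents that add atoms: tert-butyldimethylsilyl triflate CC(C)(C)[Si](C)(C)OS(=O)(=O)C(F)(F)F
Why: Silylation with a silyl triflate and a hindered pyridine base is the standard way to protect a secondary alcohol flanked by a branched carbon, and the PMB ether and alkene are inert to it.

Step 12
Reactants: 22 tert-butyl{[(2S,3R)-1-[(4-methoxybenzyl)oxy]-3,7-dimethyloct-6-en-2-yl]oxy}dimethylsilane
Product: 24 (4R,5S)-5-[(tert-butyldimethylsilyl)oxy]-6-[(4-methoxybenzyl)oxy]-4-methylhexanal, via secondary ozonide 23 (not isolated)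
Conditions: O3, CH2Cl2, -78 °C (Sudan Red 7B end point); then PPh3, -78 °C to rt
Reagents that add atoms: ozone [O-][O+]=O
Why: Ozonolysis with reductive work-up cleaves the electron-rich trisubstituted alkene much faster than ozone attacks the anisyl ring, and the dye end point guards against over-oxidation.

Step 13
Reactants: 15 (R)-4-benzyl-3-[(Z)-6,10-dimethylundec-6-en-8-ynoyl]oxazolidin-2-one; 24 (4R,5S)-5-[(tert-butyldimethylsilyl)oxy]-6-[(4-methoxybenzyl)oxy]-4-methylhexanal
Product: 27 (R)-4-benzyl-3-{(2R,3S,6R,7S)-7-[(tert-butyldimethylsilyl)oxy]-2-[(Z)-4,8-dimethylnon-4-en-6-yn-1-yl]-3-hydroxy-8-[(4-methoxybenzyl)oxy]-6-methyloctanoyl}oxazolidin-2-one, via Z boron enolate 25 (not isolated), via boron aldolate 26 (not isolated)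
Conditions: 15, Bu2BOTf, Et3N, CH2Cl2, -78 to 0 °C; 24, -78 to 0 °C; then pH 7 buffer, MeOH, 30% H2O2, 0 °C
Reagents that add atoms: none
Why: Evans syn aldol reaction: soft enolization gives the Z boron enolate 25, which reacts through a Zimmerman–Traxler chair on the face away from the benzyl group, so that the (R)-auxiliary sets C8 and C9 (2R,3S in 27) regardless of the remote centres of 24.

Step 14
Reactants: 27 syn-aldol adduct
Product: 28 (2S,3S,6R,7S)-7-[(tert-butyldimethylsilyl)oxy]-2-[(Z)-4,8-dimethylnon-4-en-6-yn-1-yl]-8-[(4-methoxybenzyl)oxy]-6-methyloctane-1,3-diol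
Conditions: LiBH4, MeOH (1 equiv), THF, 0 °C
Reagents that add atoms: none
Why: Reductive cleavage of the N-acyl oxazolidinone with LiBH4 and methanol attacks the exocyclic imide carbonyl and gives the primary alcohol without epimerization at C8, whose descriptor changes from R to S only because the priorities change.

Step 15
Reactants: 28 seco 1,3-diol (C18 and C9 hydroxyls free)
Product: 30 (2S,3S,6R,7S)-1,7-bis[(tert-butyldimethylsilyl)oxy]-2-[(Z)-4,8-dimethylnon-4-en-6-yn-1-yl]-8-[(4-methoxybenzyl)oxy]-6-methyl-3-[(triethylsilyl)oxy]octane, via mono-TBS ether 29 (not isolated)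
Conditions: TBSCl (1.05 equiv), imidazole, CH2Cl2, 0 °C; then TESCl, 4-(dimethylamino)pyridine (cat.), 0 °C to rt
Reagents that add atoms: tert-butyldimethylsilyl chloride CC(C)(C)[Si](C)(C)Cl; triethylsilyl chloride CC[Si](Cl)(CC)CC
Why: Sequential silylation relies on steric discrimination, TBSCl reacting only with the primary C18 hydroxyl at 0 °C before the smaller TESCl caps the secondary C9 hydroxyl.

Step 16
Reactants: 30 fully protected seco enyne
Product: 31 (2S,3R,6S,7S)-2,8-bis[(tert-butyldimethylsilyl)oxy]-7-[(Z)-4,8-dimethylnon-4-en-6-yn-1-yl]-3-methyl-6-[(triethylsilyl)oxy]octan-1-ol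
Conditions: DDQ, CH2Cl2/pH 7 buffer 10:1, 0 °C
Reagents that add atoms: none
Why: Oxidative PMB ether cleavage with DDQ proceeds by hydride abstraction from the electron-rich benzylic position and hydrolysis of the oxocarbenium ion, and the buffer protects the TES ether.

Step 17
Reactants: 31 seco enyne C14 alcohol
Product: 32 (2S,3R,6S,7S)-2,8-bis[(tert-butyldimethylsilyl)oxy]-7-[(Z)-4,8-dimethylnon-4-en-6-yn-1-yl]-3-methyl-6-[(triethylsilyl)oxy]octanal
Conditions: Dess–Martin periodinane, NaHCO3, CH2Cl2, 0 °C to rt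
Reagents that add atoms: none
Why: Dess–Martin oxidation under buffered, non-basic conditions should give the alpha-silyloxy aldehyde without epimerization at C13.

Step 18
Reactants: 32 seco enyne aldehyde
Product: 34 (1E,3Z,8S,9S,12R,13S)-13-[(tert-butyldimethylsilyl)oxy]-8-{[(tert-butyldimethylsilyl)oxy]methyl}-1-isopropyl-4,12-dimethyl-9-[(triethylsilyl)oxy]cyclotetradeca-1,3-dien-14-ol (target numbering; both C14 epimers), via diethylborinate 33 (not isolated)
Conditions: Ni(cod)2 (20 mol%), P(c-C5H9)3 (tricyclopentylphosphine, 40 mol%), Et3B (3 equiv), toluene, slow addition of 32 to a final 0.002 M, rt to 40 °C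
Reagents that add atoms: none
Why: Zerovalent nickel binds the alkyne of 32 together with the adjoining C3–C4 alkene and the C14 aldehyde; oxidative cyclization gives an oxanickelacyclopentene that already holds the C1–C14 bond, and ethyl transfer from Et3B to nickel, beta-hydride elimination (loss of ethene) and C–H reductive elimination then place hydrogen on C2 on the same side as C14 and release the carbinol as borinate 33, which the work-up hydrolyses. The closest known reaction type is the nickel-catalysed, Et3B-mediated reductive alkyne–aldehyde (ynal) macrocyclization, established for rings of this size; bonding at the remote alkyne carbon of conjugated 1,3-enynes and the use of alpha-silyloxy aldehydes are established in the intermolecular coupling, so that only their joint use in an all-carbon ring stretches the known scope. The one ring that closes is the 14-membered carbocycle, in the endocyclic mode: both alkyne carbons become ring members joined by an E double bond, because the tether reaches the alkyne through C3 and the bond forms at the far carbon C1. The only new stereocentre, C14, should be biased towards the 13,14-anti carbinol by the Felkin-type preference of the alpha-silyloxy aldehyde, but it needs no control since step 20 converts it into the ketone, and the E geometry is fixed by the cis addition of H and C14. The step needs bonding at C1 instead of C2 (14-membered endocyclic against 13-membered exocyclic closure) and ring closure instead of oligomerization; the first is secured by coordination of the conjugated C3–C4 alkene, which steers nickel to C2 and outweighs the bulk of the isopropyl group, the second by slow addition at high dilution. A single aldehyde, a single alkyne, fully silylated oxygens and base-free conditions should leave the epimerizable C13 centre and the Z alkene as they are.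

Step 19
Reactants: 34 macrocyclic (1E,3Z)-dienyl carbinol
Product: 35 (1E,3Z,8S,9S,12R,13S)-13-[(tert-butyldimethylsilyl)oxy]-8-{[(tert-butyldimethylsilyl)oxy]methyl}-1-isopropyl-4,12-dimethylcyclotetradeca-1,3-diene-9,14-diol (both C14 epimers)
Conditions: HF·pyridine, pyridine, THF, 0 °C
Reagents that add atoms: none
Why: Chemoselective desilylation with pyridine-buffered HF·pyridine removes the much more labile TES ether while both TBS ethers stay, and the nearly neutral medium avoids ionization of the dienyl carbinol.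

Step 20
Reactants: 35 macrocyclic 9,14-diol
Product: 36 (1E,3Z,8S,12R,13S)-13-[(tert-butyldimethylsilyl)oxy]-8-{[(tert-butyldimethylsilyl)oxy]methyl}-1-isopropyl-4,12-dimethylcyclotetradeca-1,3-diene-9,14-dione
Conditions: Dess–Martin periodinane (3 equiv), NaHCO3, CH2Cl2, 0 °C to rt, dark
Reagents that add atoms: none
Why: Dess–Martin oxidation converts both secondary carbinols in one operation, merges the C14 epimers into one dienone and is mild enough for the Z alkene and the centres at C8 and C13.

Step 21
Reactants: 36 macrocyclic dienedione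
Product: 37 (1E,3S,4R,8S,12R,13S)-13-[(tert-butyldimethylsilyl)oxy]-8-{[(tert-butyldimethylsilyl)oxy]methyl}-3,4-epoxy-1-isopropyl-4,12-dimethylcyclotetradec-1-ene-9,14-dione
Conditions: 1,2:4,5-di-O-isopropylidene-β-L-erythro-2,3-hexodiulo-2,6-pyranose (0.5 equiv), Oxone (2KHSO5·KHSO4·K2SO4), K2CO3, Bu4NHSO4, Na2B4O7/Na2EDTA buffer, MeCN/dimethoxymethane/H2O, 0 °C
Reagents that add atoms: potassium peroxymonosulfate [K+].[O-]S(=O)(=O)OO
Why: Shi asymmetric epoxidation: the electrophilic chiral dioxirane attacks the remote, more electron-rich C3–C4 alkene of the dienone instead of the carbonyl-conjugated and isopropyl-shielded C1–C2 alkene, oxygen transfer is stereospecific so that the Z alkene gives the cis oxirane, and the spiro transition-state model (vinylic hydrogen of C3 in the crowded quadrant, as for 1-phenylcyclohexene) assigns the (3S,4R) face to the L-series ketone.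

Step 22
Reactants: 37 bis-TBS ether of the target
Product: 38 target CNP0110598.2, (1E,3S,4R,8S,12R,13S)-3,4-epoxy-13-hydroxy-8-(hydroxymethyl)-1-isopropyl-4,12-dimethylcyclotetradec-1-ene-9,14-dione
Conditions: HF·pyridine, pyridine, THF, 0 °C to rt
Reagents that add atoms: none
Why: Fluoride-mediated global desilylation with buffered HF·pyridine avoids both the base that would endanger the beta-hydroxy ketone and alpha-ketol units and the strong acid that would open the oxirane.

Compound list
1 | propargyl alcohol | C#CCO | starting material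
2 | bromomagnesium (Z)-3-(bromomagnesio)-2-methylprop-2-en-1-olate | Br[Mg]OC/C(C)=C\[Mg]Br | intermediate
3 | (Z)-3-iodo-2-methylprop-2-en-1-ol | OC/C(C)=C\I | intermediate
4 | 3-methylbut-1-yne | CC(C)C#C | starting material
5 | (Z)-2,6-dimethylhept-2-en-4-yn-1-ol | CC(C)C#C/C=C(/C)CO | intermediate
6 | (Z)-1-bromo-2,6-dimethylhept-2-en-4-yne | CC(C)C#C/C=C(/C)CBr | intermediate
7 | (4-bromobutoxy)(tert-butyl)dimethylsilane | BrCCCCO[Si](C)(C)C(C)(C)C | starting material
8 | [4-(tert-butyldimethylsilyloxy)butyl]magnesium bromide | Br[Mg]CCCCO[Si](C)(C)C(C)(C)C | intermediate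
9 | (Z)-tert-butyl[(6,10-dimethylundec-6-en-8-yn-1-yl)oxy]dimethylsilane | CC(C)C#C/C=C(/C)CCCCCO[Si](C)(C)C(C)(C)C | intermediate
10 | (Z)-6,10-dimethylundec-6-en-8-yn-1-ol | CC(C)C#C/C=C(/C)CCCCCO | intermediate
11 | (Z)-6,10-dimethylundec-6-en-8-ynal | CC(C)C#C/C=C(/C)CCCCC=O | intermediate
12 | (Z)-6,10-dimethylundec-6-en-8-ynoic acid | CC(C)C#C/C=C(/C)CCCCC(=O)O | intermediate
13 | (R)-4-benzyloxazolidin-2-one | O=C1N[C@H](Cc2ccccc2)CO1 | starting material
14 | (Z)-6,10-dimethylundec-6-en-8-ynoic pivalic anhydride | CC(C)C#C/C=C(/C)CCCCC(=O)OC(=O)C(C)(C)C | intermediate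
15 | (R)-4-benzyl-3-[(Z)-6,10-dimethylundec-6-en-8-ynoyl]oxazolidin-2-one | CC(C)C#C/C=C(/C)CCCCC(=O)N1[C@H](Cc2ccccc2)COC1=O | intermediate
16 | (R)-citronellal, (R)-3,7-dimethyloct-6-enal | O=CC[C@H](C)CCC=C(C)C | starting material
17 | (2S,3R)-3,7-dimethyl-2-[(phenylamino)oxy]oct-6-enal | O=C[C@@H](ONc1ccccc1)[C@H](C)CCC=C(C)C | intermediate
18 | (2S,3R)-3,7-dimethyl-2-[(phenylamino)oxy]oct-6-en-1-ol | OC[C@@H](ONc1ccccc1)[C@H](C)CCC=C(C)C | intermediate
19 | (2S,3R)-3,7-dimethyloct-6-ene-1,2-diol | OC[C@@H](O)[C@H](C)CCC=C(C)C | intermediate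
20 | dibutylstannylene acetal of diol 19 | CCCC[Sn]1(CCCC)OC[C@H]([C@H](C)CCC=C(C)C)O1 | intermediate
21 | (2S,3R)-1-[(4-methoxybenzyl)oxy]-3,7-dimethyloct-6-en-2-ol | COc1ccc(COC[C@@H](O)[C@H](C)CCC=C(C)C)cc1 | intermediate
22 | tert-butyl{[(2S,3R)-1-[(4-methoxybenzyl)oxy]-3,7-dimethyloct-6-en-2-yl]oxy}dimethylsilane | COc1ccc(COC[C@@H](O[Si](C)(C)C(C)(C)C)[C@H](C)CCC=C(C)C)cc1 | intermediate
23 | secondary ozonide (3,3-dimethyl-1,2,4-trioxolane) of 22, ozonide carbon unspecified | CC1(C)OOC(CC[C@@H](C)[C@H](O[Si](C)(C)C(C)(C)C)COCc2ccc(OC)cc2)O1 | intermediate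
24 | (4R,5S)-5-[(tert-butyldimethylsilyl)oxy]-6-[(4-methoxybenzyl)oxy]-4-methylhexanal | O=CCC[C@@H](C)[C@H](O[Si](C)(C)C(C)(C)C)COCc1ccc(OC)cc1 | intermediate
25 | Z dibutylboron enolate of imide 15 | CC(C)C#C/C=C(/C)CCC/C=C(\OB(CCCC)CCCC)N1[C@H](Cc2ccccc2)COC1=O | intermediate
26 | O-dibutylboryl aldolate of 27 | CC(C)C#C/C=C(/C)CCC[C@@H](C(=O)N1[C@H](Cc2ccccc2)COC1=O)[C@@H](OB(CCCC)CCCC)CC[C@@H](C)[C@H](O[Si](C)(C)C(C)(C)C)COCc1ccc(OC)cc1 | intermediate
27 | (R)-4-benzyl-3-{(2R,3S,6R,7S)-7-[(tert-butyldimethylsilyl)oxy]-2-[(Z)-4,8-dimethylnon-4-en-6-yn-1-yl]-3-hydroxy-8-[(4-methoxybenzyl)oxy]-6-methyloctanoyl}oxazolidin-2-one | CC(C)C#C/C=C(/C)CCC[C@@H](C(=O)N1[C@H](Cc2ccccc2)COC1=O)[C@@H](O)CC[C@@H](C)[C@H](O[Si](C)(C)C(C)(C)C)COCc1ccc(OC)cc1 | intermediate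
28 | (2S,3S,6R,7S)-7-[(tert-butyldimethylsilyl)oxy]-2-[(Z)-4,8-dimethylnon-4-en-6-yn-1-yl]-8-[(4-methoxybenzyl)oxy]-6-methyloctane-1,3-diol | CC(C)C#C/C=C(/C)CCC[C@@H](CO)[C@@H](O)CC[C@@H](C)[C@H](O[Si](C)(C)C(C)(C)C)COCc1ccc(OC)cc1 | intermediate
29 | 1-O-TBS ether of 28 (C18 oxygen silylated, C9 hydroxyl free) | CC(C)C#C/C=C(/C)CCC[C@@H](CO[Si](C)(C)C(C)(C)C)[C@@H](O)CC[C@@H](C)[C@H](O[Si](C)(C)C(C)(C)C)COCc1ccc(OC)cc1 | intermediate
30 | (2S,3S,6R,7S)-1,7-bis[(tert-butyldimethylsilyl)oxy]-2-[(Z)-4,8-dimethylnon-4-en-6-yn-1-yl]-8-[(4-methoxybenzyl)oxy]-6-methyl-3-[(triethylsilyl)oxy]octane | CC(C)C#C/C=C(/C)CCC[C@@H](CO[Si](C)(C)C(C)(C)C)[C@@H](O[Si](CC)(CC)CC)CC[C@@H](C)[C@H](O[Si](C)(C)C(C)(C)C)COCc1ccc(OC)cc1 | intermediate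
31 | (2S,3R,6S,7S)-2,8-bis[(tert-butyldimethylsilyl)oxy]-7-[(Z)-4,8-dimethylnon-4-en-6-yn-1-yl]-3-methyl-6-[(triethylsilyl)oxy]octan-1-ol | CC(C)C#C/C=C(/C)CCC[C@@H](CO[Si](C)(C)C(C)(C)C)[C@@H](O[Si](CC)(CC)CC)CC[C@@H](C)[C@H](O[Si](C)(C)C(C)(C)C)CO | intermediate
32 | (2S,3R,6S,7S)-2,8-bis[(tert-butyldimethylsilyl)oxy]-7-[(Z)-4,8-dimethylnon-4-en-6-yn-1-yl]-3-methyl-6-[(triethylsilyl)oxy]octanal | CC(C)C#C/C=C(/C)CCC[C@@H](CO[Si](C)(C)C(C)(C)C)[C@@H](O[Si](CC)(CC)CC)CC[C@@H](C)[C@H](O[Si](C)(C)C(C)(C)C)C=O | intermediate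
33 | O-diethylboryl ether of carbinol 34, C14 unspecified | CC(C)/C1=C\C=C(\C)CCC[C@@H](CO[Si](C)(C)C(C)(C)C)[C@@H](O[Si](CC)(CC)CC)CC[C@@H](C)[C@H](O[Si](C)(C)C(C)(C)C)C1OB(CC)CC | intermediate
34 | (1E,3Z,8S,9S,12R,13S)-13-[(tert-butyldimethylsilyl)oxy]-8-{[(tert-butyldimethylsilyl)oxy]methyl}-1-isopropyl-4,12-dimethyl-9-[(triethylsilyl)oxy]cyclotetradeca-1,3-dien-14-ol, C14 unspecified | CC(C)/C1=C\C=C(\C)CCC[C@@H](CO[Si](C)(C)C(C)(C)C)[C@@H](O[Si](CC)(CC)CC)CC[C@@H](C)[C@H](O[Si](C)(C)C(C)(C)C)C1O | intermediate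
35 | (1E,3Z,8S,9S,12R,13S)-13-[(tert-butyldimethylsilyl)oxy]-8-{[(tert-butyldimethylsilyl)oxy]methyl}-1-isopropyl-4,12-dimethylcyclotetradeca-1,3-diene-9,14-diol, C14 unspecified | CC(C)/C1=C\C=C(\C)CCC[C@@H](CO[Si](C)(C)C(C)(C)C)[C@@H](O)CC[C@@H](C)[C@H](O[Si](C)(C)C(C)(C)C)C1O | intermediate
36 | (1E,3Z,8S,12R,13S)-13-[(tert-butyldimethylsilyl)oxy]-8-{[(tert-butyldimethylsilyl)oxy]methyl}-1-isopropyl-4,12-dimethylcyclotetradeca-1,3-diene-9,14-dione | CC(C)/C1=C\C=C(\C)CCC[C@@H](CO[Si](C)(C)C(C)(C)C)C(=O)CC[C@@H](C)[C@H](O[Si](C)(C)C(C)(C)C)C1=O | intermediate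
37 | (1E,3S,4R,8S,12R,13S)-13-[(tert-butyldimethylsilyl)oxy]-8-{[(tert-butyldimethylsilyl)oxy]methyl}-3,4-epoxy-1-isopropyl-4,12-dimethylcyclotetradec-1-ene-9,14-dione | CC(C)/C1=C\[C@@H]2O[C@]2(C)CCC[C@@H](CO[Si](C)(C)C(C)(C)C)C(=O)CC[C@@H](C)[C@H](O[Si](C)(C)C(C)(C)C)C1=O | intermediate
38 | CNP0110598.2, (1E,3S,4R,8S,12R,13S)-3,4-epoxy-13-hydroxy-8-(hydroxymethyl)-1-isopropyl-4,12-dimethylcyclotetradec-1-ene-9,14-dione | CC(C)/C1=C\[C@@H]2O[C@]2(C)CCC[C@@H](CO)C(=O)CC[C@@H](C)[C@H](O)C1=O | target

Total step count: 22.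
Longest linear sequence: 17 steps (steps 1–7 and 13–22, from propargyl alcohol). The citronellal branch (steps 8–12) joins at step 13.

Steps most likely to fail

Step 18, the reductive macrocyclization.
- **What may go wrong:** bonding may occur at C2 with exocyclic closure. Intermolecular coupling may outrun ring closure. The aldehyde may be consumed by ethyl transfer or simple reduction.
- **Fallback:** the same C1–C14 bond is made from a preformed alkenyl iodide by chromium/nickel chemistry instead of by catalytic reductive coupling. It sets out from alcohol 31.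
- Copper-catalysed syn hydroboration (CuCl, NaOtBu, PPh3, B2pin2, MeOH, THF) places boron on the alkyne carbon remote from a conjugating substituent. It should give the (1Z,3Z)-dienyl pinacolboronate F1.
- Iododeboronation with retention (NaOH, I2, THF, 0 °C) gives the (1E,3Z)-dienyl iodide F2.
- Dess–Martin oxidation gives the iodo aldehyde F3.
- A Nozaki–Hiyama–Kishi macrocyclization (CrCl2, NiCl2 cat., DMSO/THF, high dilution) closes the ring and comes back to the route at carbinol 34.

Step 21, the epoxidation.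
- **What may go wrong:** the ring conformation instead of the catalyst may decide which face is exposed, which would mean poor or inverted facial selectivity. Oxygen transfer to the ketone-deactivated diene may also be sluggish.
- **Fallback:** substrate control with delivery of oxygen from the side opposite to the exposed one. It sets out from dienedione 36.
- NBS in aqueous acetone at 0 °C should form the bromonium ion on the outer face. Water should then open it at the tertiary C4 from the other side to give the (3R,4R)-bromohydrin F4.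
- Ag2O in CH2Cl2 closes the oxirane with inversion at C3 under neutral conditions. This is a net cis delivery of oxygen to the face that a direct oxidant does not reach, and it rejoins the route at 37.

Step 4, the allylic coupling.
- **What may go wrong:** the organocopper species may attack at the gamma carbon or at the far alkyne terminus of the enynyl bromide (allylic or 1,5-transposition). The Z/E geometry may scramble through an allylcopper intermediate.
- **Fallback:** the order of bond formation is changed so that no alkyne is present in the allylic electrophile. It sets out from iodo alcohol 3.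
- Appel bromination gives (Z)-3-bromo-1-iodo-2-methylprop-1-ene F5.
- Coupling with Grignard reagent 8 under Li2CuCl4 catalysis at -78 °C gives the (Z)-alkenyl iodide F6.
- Sonogashira coupling of F6 with alkyne 4 rejoins the route at silyl ether 9.

Further compounds
F1 | step 18 | (1Z,3Z)-dienyl pinacolboronate, boron on C1 of alcohol 31 after syn H–B addition | CC(C)/C(B1OC(C)(C)C(C)(C)O1)=C\C=C(\C)CCC[C@@H](CO[Si](C)(C)C(C)(C)C)[C@@H](O[Si](CC)(CC)CC)CC[C@@H](C)[C@H](O[Si](C)(C)C(C)(C)C)CO
F2 | step 18 | (1E,3Z)-1-iodo-1-isopropyl dienyl alcohol | CC(C)/C(I)=C\C=C(\C)CCC[C@@H](CO[Si](C)(C)C(C)(C)C)[C@@H](O[Si](CC)(CC)CC)CC[C@@H](C)[C@H](O[Si](C)(C)C(C)(C)C)CO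
F3 | step 18 | (1E,3Z)-1-iodo-1-isopropyl dienyl aldehyde | CC(C)/C(I)=C\C=C(\C)CCC[C@@H](CO[Si](C)(C)C(C)(C)C)[C@@H](O[Si](CC)(CC)CC)CC[C@@H](C)[C@H](O[Si](C)(C)C(C)(C)C)C=O
F4 | step 21 | (1E,3R,4R,8S,12R,13S)-3-bromo-4-hydroxy enedione bis-TBS ether | CC(C)/C1=C\[C@@H](Br)[C@@](O)(C)CCC[C@@H](CO[Si](C)(C)C(C)(C)C)C(=O)CC[C@@H](C)[C@H](O[Si](C)(C)C(C)(C)C)C1=O
F5 | step 4 | (Z)-3-bromo-1-iodo-2-methylprop-1-ene | BrC/C(C)=C\I
F6 | step 4 | (Z)-tert-butyl[(7-iodo-6-methylhept-6-en-1-yl)oxy]dimethylsilane | I/C=C(/C)CCCCCO[Si](C)(C)C(C)(C)C
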